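The route rests on cutting both ring B oxygens back to dioxygen: in the target the C5 ester oxygen and the C8 ketone oxygen sit 1,4 to each other across the C6=C7 double bond of the seven-membered ring B. Singlet oxygen adds across C5 and C8 of a ring B 5,7-diene in one (4+2) step, which forms both C–O bonds, sets C5 and leaves the olefin in place; base-induced opening of the peroxide then gives the C5 alcohol and the C8 enone. The precursor is the trans-fused hydroazulene diene with ring A complete (C1 acetate, C3 hydroxy and isopropyl, C10 methyl), assembled on a cyclopentenone and closed by metathesis with the C7 methyl already in place.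

Key step: step 14

Remark on locants: ring A = C1–C2–C3–C4–C10, ring B = C4–C5–C6–C7–C8–C9–C10; β is the face of the C10 methyl group, α the opposite face; all intermediates keep these locants (the ring A carbon that bears the methyl group is C10 from the start).
Remark on materials: (S)-4-(tert-butyldimethylsilyloxy)cyclopent-2-en-1-one and (Z)-3-methylpent-2-en-4-yn-1-ol are assumed to be commercial; TBS = tert-butyldimethylsilyl, TMS = trimethylsilyl.

Step 1
Reactants: 1 (S)-4-(tert-butyldimethylsilyloxy)cyclopent-2-en-1-one; 2 iodine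
Product: 3 (S)-4-(tert-butyldimethylsilyloxy)-2-iodocyclopent-2-en-1-one
Conditions: I2, pyridine, CH2Cl2, 0 °C to rt
Reagents that add atoms: iodine, II
Why: Pyridine-mediated α-iodination of the enone (conjugate addition of pyridine, iodination of the enolate, elimination) should place iodine on the future C10 without touching the C3 silyloxy stereocentre.

Step 2
Reactants: 3 (S)-4-(tert-butyldimethylsilyloxy)-2-iodocyclopent-2-en-1-one; 4 tetramethylstannane
Product: 5 (S)-4-(tert-butyldimethylsilyloxy)-2-methylcyclopent-2-en-1-one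
Conditions: Me4Sn, Pd2(dba)3 (cat.), AsPh3, CuI, NMP, 60 °C
Reagents that add atoms: tetramethylstannane, C[Sn](C)(C)C
Why: Stille coupling of the alkenyl iodide transfers the future C10 methyl group under neutral conditions that spare the base-sensitive γ-silyloxy enone.

Step 3
Reactants: 5 (S)-4-(tert-butyldimethylsilyloxy)-2-methylcyclopent-2-en-1-one; 6 vinylmagnesium bromide; 7 chlorotrimethylsilane
Product: 8 3α-(tert-butyldimethylsilyloxy)-10-methyl-1-(trimethylsilyloxy)-4β-vinylcyclopent-1(10)-ene
Conditions: vinylMgBr, CuBr·SMe2 (cat.), TMSCl, THF, −78 °C; Et3N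
Reagents that add atoms: vinylmagnesium bromide, C=C[Mg]Br; chlorotrimethylsilane, C[Si](C)(C)Cl
Why: Copper-catalysed conjugate addition with silyl trapping should deliver the vinyl group to C4 anti to the neighbouring C3 silyloxy group, as in prostaglandin-type additions to 4-silyloxycyclopentenones, and fixes the enol ether at C1=C10.

Step 4
Reactants: 9 (Z)-3-methylpent-2-en-4-yn-1-ol; 10 phosphorus tribromide
Product: 11 (2Z)-1-bromo-3-methylpent-2-en-4-yne
Conditions: PBr3, pyridine (cat.), Et2O, −20 to 0 °C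
Reagents that add atoms: phosphorus tribromide, BrP(Br)Br
Why: SN2 bromination of the primary allylic alcohol should keep the Z geometry, because the enyne cannot scramble by allylic transposition the way a dienyl halide could.

Step 5
Reactants: 8 3α-(tert-butyldimethylsilyloxy)-10-methyl-1-(trimethylsilyloxy)-4β-vinylcyclopent-1(10)-ene; 11 (2Z)-1-bromo-3-methylpent-2-en-4-yne
Product: 13 3α-(tert-butyldimethylsilyloxy)-10β-methyl-10α-[(2Z)-3-methylpent-2-en-4-yn-1-yl]-4β-vinylcyclopentan-1-one, via lithium enolate 12 (not isolated)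
Conditions: MeLi, THF, 0 °C; then 11, DMPU, −78 to −20 °C
Reagents that add atoms: (2Z)-1-bromo-3-methylpent-2-en-4-yne, BrC/C=C(C)\C#C
Why: Cleavage of the silyl enol ether gives the regiodefined lithium enolate, and its SN2 C-alkylation by the allylic bromide should occur anti to the adjacent C4 vinyl group, creating the C10 quaternary centre with methyl β and the side arm α.

Step 6
Reactants: 13 3α-(tert-butyldimethylsilyloxy)-10β-methyl-10α-[(2Z)-3-methylpent-2-en-4-yn-1-yl]-4β-vinylcyclopentan-1-one
Product: 14 10β-methyl-10α-[(2Z)-3-methylpent-2-en-4-yn-1-yl]-4β-vinylcyclopent-2-en-1-one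
Conditions: DBU, CH2Cl2, 0 °C
Reagents that add atoms: none
Why: E1cB elimination of the β-silyloxy group through the only possible enolate (C2 side, C10 being quaternary) should give the C2=C3 enone without touching C4 or C10.

Step 7
Reactants: 14 10β-methyl-10α-[(2Z)-3-methylpent-2-en-4-yn-1-yl]-4β-vinylcyclopent-2-en-1-one; 15 isopropylmagnesium chloride
Product: 17 3-isopropyl-10β-methyl-10α-[(2Z)-3-methylpent-2-en-4-yn-1-yl]-4β-vinylcyclopent-2-en-1-one, via magnesium enolate 16 (not isolated)
Conditions: iPrMgCl, CuBr·SMe2 (cat.), THF, −78 °C; then PhS(Cl)=NtBu, −78 °C to rt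
Reagents that add atoms: isopropylmagnesium chloride, CC(C)[Mg]Cl
Why: Copper-catalysed conjugate addition places isopropyl on C3, and sulfinimidoyl chloride dehydrogenation of the resulting enolate (S-attack at C2, then syn elimination of the C3 hydrogen) should restore the enone, which erases the transient C3 stereocentre.

Step 8
Reactants: 17 3-isopropyl-10β-methyl-10α-[(2Z)-3-methylpent-2-en-4-yn-1-yl]-4β-vinylcyclopent-2-en-1-one; 18 hydrogen peroxide
Product: 19 2α,3α-epoxy-3β-isopropyl-10β-methyl-10α-[(2Z)-3-methylpent-2-en-4-yn-1-yl]-4β-vinylcyclopentan-1-one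
Conditions: H2O2 (30% aq.), NaOH (cat.), MeOH, 0 °C
Reagents that add atoms: hydrogen peroxide, OO
Why: In this Weitz–Scheffer nucleophilic epoxidation the hydroperoxide should add to C3 from the α face, anti to the vicinal β vinyl group at C4 and the β methyl at C10, so that the C3–O bond is set on the α face.

Step 9
Reactants: 19 2α,3α-epoxy-3β-isopropyl-10β-methyl-10α-[(2Z)-3-methylpent-2-en-4-yn-1-yl]-4β-vinylcyclopentan-1-one
Product: 20 3α-hydroxy-3β-isopropyl-10β-methyl-10α-[(2Z)-3-methylpent-2-en-4-yn-1-yl]-4β-vinylcyclopentan-1-one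
Conditions: SmI2, THF–MeOH, −90 °C
Reagents that add atoms: none
Why: Single-electron reductive opening of the α,β-epoxy ketone cleaves only the C2–O bond, so the tertiary C3 alcohol (OH α, isopropyl β) keeps the configuration set in the epoxide.

Step 10
Reactants: 20 3α-hydroxy-3β-isopropyl-10β-methyl-10α-[(2Z)-3-methylpent-2-en-4-yn-1-yl]-4β-vinylcyclopentan-1-one
Product: 21 3β-isopropyl-10β-methyl-10α-[(2Z)-3-methylpent-2-en-4-yn-1-yl]-4β-vinylcyclopentane-1β,3α-diol
Conditions: Me4NBH(OAc)3, MeCN–AcOH, −30 °C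
Reagents that add atoms: none
Why: In this hydroxyl-directed (Evans–Saksena) reduction the acetoxyborohydride bound to the C3 oxygen should deliver hydride to the C1 carbonyl from the α face, giving the 1,3-anti diol with the C1 hydroxyl β.

Step 11
Reactants: 21 3β-isopropyl-10β-methyl-10α-[(2Z)-3-methylpent-2-en-4-yn-1-yl]-4β-vinylcyclopentane-1β,3α-diol; 22 acetic anhydride
Product: 23 1β-acetoxy-3β-isopropyl-10β-methyl-10α-[(2Z)-3-methylpent-2-en-4-yn-1-yl]-4β-vinylcyclopentan-3α-ol
Conditions: Ac2O, pyridine, DMAP (cat.), CH2Cl2, 0 °C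
Reagents that add atoms: acetic anhydride, CC(=O)OC(C)=O
Why: Nucleophile-catalysed acylation should acetylate the secondary C1 alcohol and leave the hindered tertiary C3 alcohol free.

Step 12
Reactants: 23 1β-acetoxy-3β-isopropyl-10β-methyl-10α-[(2Z)-3-methylpent-2-en-4-yn-1-yl]-4β-vinylcyclopentan-3α-ol
Product: 24 1β-acetoxy-3β-isopropyl-10β-methyl-10α-[(2Z)-3-methylpenta-2,4-dien-1-yl]-4β-vinylcyclopentan-3α-ol
Conditions: Zn dust activated with Cu(OAc)2 and AgNO3, MeOH–H2O, rt
Reagents that add atoms: none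
Why: Zinc–copper–silver semi-reduction is selective for conjugated triple bonds, so the terminal enyne should become the (Z)-dienyl arm while the isolated vinyl group, the acetate and the trisubstituted olefin geometry stay untouched.

Step 13
Reactants: 24 1β-acetoxy-3β-isopropyl-10β-methyl-10α-[(2Z)-3-methylpenta-2,4-dien-1-yl]-4β-vinylcyclopentan-3α-ol
Product: 25 1β-acetoxy-3β-isopropyl-7,10β-dimethyl-4αH-bicyclo[5.3.0]deca-5,7-dien-3α-ol (trans-fused ring B 5,7-diene)
Conditions: second-generation Grubbs catalyst (cat.), CH2Cl2 (high dilution), 40 °C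
Reagents that add atoms: none
Why: Ring-closing metathesis between the C4 vinyl group and the terminal olefin of the dienyl arm should form C5=C6 and the seven-membered ring with trans fusion inherited from the trans arms, since attack at the internal C7=C8 bond would need a strained trans-fused five-membered ring.

Step 14
Reactants: 25 1β-acetoxy-3β-isopropyl-7,10β-dimethyl-4αH-bicyclo[5.3.0]deca-5,7-dien-3α-ol; 26 dioxygen
Product: 27 1β-acetoxy-5α,8α-epidioxy-3β-isopropyl-7,10β-dimethyl-4αH-bicyclo[5.3.0]dec-6-en-3α-ol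
Conditions: O2, tetraphenylporphyrin (cat.), visible light, CH2Cl2, −20 °C
Reagents that add atoms: dioxygen, O=O
Why: Energy transfer from the excited sensitiser gives singlet oxygen, which adds suprafacially to the s-cis diene C5=C6–C7=C8 held in ring B in a concerted (4+2) cycloaddition that forms the C5–O and C8–O bonds and shifts the olefin to C6=C7. The closest known reaction type is the photooxygenation of cyclohepta-1,3-dienes and other cyclic 1,3-dienes to bicyclic endoperoxides. The six-membered 1,2-dioxine ring closes in cycloaddition mode, both ring bonds being made in the same step. C5 and C8 are both set by the face of approach: oxygen should come from the α face, anti to the axial β methyl at C10 and the β isopropyl at C3, and the α hydroxyl at C3 can assist by hydrogen bonding, while the suprafacial addition ties the two new centres cis to each other. The step needs face selectivity and (4+2) addition in preference to ene reaction; the trans ring fusion with its β angular methyl secures the first and the enforced s-cis geometry of the ring diene the second.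

Step 15
Reactants: 27 1β-acetoxy-5α,8α-epidioxy-3β-isopropyl-7,10β-dimethyl-4αH-bicyclo[5.3.0]dec-6-en-3α-ol
Product: 28 1β-acetoxy-3α,5α-dihydroxy-3β-isopropyl-7,10β-dimethyl-4αH-bicyclo[5.3.0]dec-6-en-8-one
Conditions: Et3N, CH2Cl2, 0 °C to rt
Reagents that add atoms: none
Why: In this Kornblum–DeLaMare rearrangement the amine should remove the C8 hydrogen, which lies next to the C9 methylene and is less shielded than the C5 hydrogen beside the ring fusion and the β isopropyl group, so that the O–O bond breaks, C8 becomes the enone carbonyl and C5 keeps its α oxygen as the free alcohol.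

Step 16
Reactants: 29 4-hydroxybenzoic acid; 30 tert-butyldimethylsilyl chloride
Product: 32 4-(tert-butyldimethylsilyloxy)benzoic acid, via bis-silyl derivative 31 (not isolated)
Conditions: TBSCl, imidazole, DMF, rt; then K2CO3, THF–MeOH–H2O, rt
Reagents that add atoms: tert-butyldimethylsilyl chloride, CC(C)(C)[Si](C)(C)Cl
Why: Silylation of both acidic sites followed by selective hydrolysis of the labile silyl ester should leave the phenol protected and the acid free.

Step 17
Reactants: 28 1β-acetoxy-3α,5α-dihydroxy-3β-isopropyl-7,10β-dimethyl-4αH-bicyclo[5.3.0]dec-6-en-8-one; 32 4-(tert-butyldimethylsilyloxy)benzoic acid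
Product: 33 1β-acetoxy-5α-[4-(tert-butyldimethylsilyloxy)benzoyloxy]-3α-hydroxy-3β-isopropyl-7,10β-dimethyl-4αH-bicyclo[5.3.0]dec-6-en-8-one
Conditions: DCC, DMAP, CH2Cl2, rt
Reagents that add atoms: 4-(tert-butyldimethylsilyloxy)benzoic acid, OC(=O)c1ccc(O[Si](C)(C)C(C)(C)C)cc1
Why: Steglich esterification should acylate the secondary allylic C5 alcohol with retention (the C5–O bond is not broken), the tertiary C3 alcohol being too hindered to compete.

Step 18
Reactants: 33 1β-acetoxy-5α-[4-(tert-butyldimethylsilyloxy)benzoyloxy]-3α-hydroxy-3β-isopropyl-7,10β-dimethyl-4αH-bicyclo[5.3.0]dec-6-en-8-one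
Product: 34 1β-acetoxy-3α-hydroxy-5α-(4-hydroxybenzoyloxy)-3β-isopropyl-7,10β-dimethyl-4αH-bicyclo[5.3.0]dec-6-en-8-one (target CNP0087181.1)
Conditions: TBAF, AcOH, THF, 0 °C
Reagents that add atoms: none
Why: Fluoride-induced desilylation should cleave the aryl silyl ether far faster than either ester, and the acetic acid buffer keeps the phenoxide from promoting acyl transfer.

Compound list
1 | (S)-4-(tert-butyldimethylsilyloxy)cyclopent-2-en-1-one | O=C1C=C[C@@H](O[Si](C)(C)C(C)(C)C)C1 | starting material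
2 | iodine | II | starting material
3 | (S)-4-(tert-butyldimethylsilyloxy)-2-iodocyclopent-2-en-1-one | O=C1C(I)=C[C@@H](O[Si](C)(C)C(C)(C)C)C1 | intermediate
4 | tetramethylstannane | C[Sn](C)(C)C | starting material
5 | (S)-4-(tert-butyldimethylsilyloxy)-2-methylcyclopent-2-en-1-one | O=C1C(C)=C[C@@H](O[Si](C)(C)C(C)(C)C)C1 | intermediate
6 | vinylmagnesium bromide | C=C[Mg]Br | starting material
7 | chlorotrimethylsilane | C[Si](C)(C)Cl | starting material
8 | 3α-(tert-butyldimethylsilyloxy)-10-methyl-1-(trimethylsilyloxy)-4β-vinylcyclopent-1(10)-ene | C[Si](C)(C)OC1=C(C)[C@H](C=C)[C@@H](O[Si](C)(C)C(C)(C)C)C1 | intermediate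
9 | (Z)-3-methylpent-2-en-4-yn-1-ol | OC/C=C(C)\C#C | starting material
10 | phosphorus tribromide | BrP(Br)Br | starting material
11 | (2Z)-1-bromo-3-methylpent-2-en-4-yne | BrC/C=C(C)\C#C | intermediate
12 | lithium enolate of the 10-methyl-4β-vinyl-3α-silyloxy ketone (C1–OLi, C1=C10) | [Li]OC1=C(C)[C@H](C=C)[C@@H](O[Si](C)(C)C(C)(C)C)C1 | intermediate
13 | 3α-(tert-butyldimethylsilyloxy)-10β-methyl-10α-[(2Z)-3-methylpent-2-en-4-yn-1-yl]-4β-vinylcyclopentan-1-one | O=C1C[C@H](O[Si](C)(C)C(C)(C)C)[C@@H](C=C)[C@]1(C)C/C=C(C)\C#C | intermediate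
14 | 10β-methyl-10α-[(2Z)-3-methylpent-2-en-4-yn-1-yl]-4β-vinylcyclopent-2-en-1-one | O=C1C=C[C@@H](C=C)[C@]1(C)C/C=C(C)\C#C | intermediate
15 | isopropylmagnesium chloride | CC(C)[Mg]Cl | starting material
16 | chloromagnesium enolate of the 3α-isopropyl adduct (C1–OMgCl, C1=C2) | Cl[Mg]OC1=C[C@H](C(C)C)[C@@H](C=C)[C@]1(C)C/C=C(C)\C#C | intermediate
17 | 3-isopropyl-10β-methyl-10α-[(2Z)-3-methylpent-2-en-4-yn-1-yl]-4β-vinylcyclopent-2-en-1-one | O=C1C=C(C(C)C)[C@@H](C=C)[C@]1(C)C/C=C(C)\C#C | intermediate
18 | hydrogen peroxide | OO | starting material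
19 | 2α,3α-epoxy-3β-isopropyl-10β-methyl-10α-[(2Z)-3-methylpent-2-en-4-yn-1-yl]-4β-vinylcyclopentan-1-one | O=C1[C@@H]2O[C@]2(C(C)C)[C@@H](C=C)[C@]1(C)C/C=C(C)\C#C | intermediate
20 | 3α-hydroxy-3β-isopropyl-10β-methyl-10α-[(2Z)-3-methylpent-2-en-4-yn-1-yl]-4β-vinylcyclopentan-1-one | O=C1C[C@@](O)(C(C)C)[C@@H](C=C)[C@]1(C)C/C=C(C)\C#C | intermediate
21 | 3β-isopropyl-10β-methyl-10α-[(2Z)-3-methylpent-2-en-4-yn-1-yl]-4β-vinylcyclopentane-1β,3α-diol | O[C@H]1C[C@@](O)(C(C)C)[C@@H](C=C)[C@]1(C)C/C=C(C)\C#C | intermediate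
22 | acetic anhydride | CC(=O)OC(C)=O | starting material
23 | 1β-acetoxy-3β-isopropyl-10β-methyl-10α-[(2Z)-3-methylpent-2-en-4-yn-1-yl]-4β-vinylcyclopentan-3α-ol | CC(=O)O[C@H]1C[C@@](O)(C(C)C)[C@@H](C=C)[C@]1(C)C/C=C(C)\C#C | intermediate
24 | 1β-acetoxy-3β-isopropyl-10β-methyl-10α-[(2Z)-3-methylpenta-2,4-dien-1-yl]-4β-vinylcyclopentan-3α-ol | CC(=O)O[C@H]1C[C@@](O)(C(C)C)[C@@H](C=C)[C@]1(C)C/C=C(C)\C=C | intermediate
25 | 1β-acetoxy-3β-isopropyl-7,10β-dimethyl-4αH-bicyclo[5.3.0]deca-5,7-dien-3α-ol (trans-fused ring B 5,7-diene) | CC(=O)O[C@H]1C[C@@](O)(C(C)C)[C@H]2C=CC(C)=CC[C@]12C | intermediate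
26 | dioxygen (used as singlet oxygen) | O=O | starting material
27 | 1β-acetoxy-5α,8α-epidioxy-3β-isopropyl-7,10β-dimethyl-4αH-bicyclo[5.3.0]dec-6-en-3α-ol | CC(=O)O[C@H]1C[C@@](O)(C(C)C)[C@H]2[C@H]3C=C(C)[C@H](OO3)C[C@]12C | intermediate
28 | 1β-acetoxy-3α,5α-dihydroxy-3β-isopropyl-7,10β-dimethyl-4αH-bicyclo[5.3.0]dec-6-en-8-one | CC(=O)O[C@H]1C[C@@](O)(C(C)C)[C@H]2[C@H](O)C=C(C)C(=O)C[C@]12C | intermediate
29 | 4-hydroxybenzoic acid | OC(=O)c1ccc(O)cc1 | starting material
30 | tert-butyldimethylsilyl chloride | CC(C)(C)[Si](C)(C)Cl | starting material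
31 | tert-butyldimethylsilyl 4-(tert-butyldimethylsilyloxy)benzoate | CC(C)(C)[Si](C)(C)OC(=O)c1ccc(O[Si](C)(C)C(C)(C)C)cc1 | intermediate
32 | 4-(tert-butyldimethylsilyloxy)benzoic acid | OC(=O)c1ccc(O[Si](C)(C)C(C)(C)C)cc1 | intermediate
33 | 1β-acetoxy-5α-[4-(tert-butyldimethylsilyloxy)benzoyloxy]-3α-hydroxy-3β-isopropyl-7,10β-dimethyl-4αH-bicyclo[5.3.0]dec-6-en-8-one | CC(=O)O[C@H]1C[C@@](O)(C(C)C)[C@H]2[C@H](OC(=O)c3ccc(O[Si](C)(C)C(C)(C)C)cc3)C=C(C)C(=O)C[C@]12C | intermediate
34 | 1β-acetoxy-3α-hydroxy-5α-(4-hydroxybenzoyloxy)-3β-isopropyl-7,10β-dimethyl-4αH-bicyclo[5.3.0]dec-6-en-8-one (CNP0087181.1) | CC(=O)O[C@H]1C[C@@](O)(C(C)C)[C@H]2[C@H](OC(=O)c3ccc(O)cc3)C=C(C)C(=O)C[C@]12C | target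

Total step count: 18.
Longest linear sequence: 16 steps (1, 2, 3, 5–15, 17, 18), from 1 to 34; steps 4 and 16 are side branches.

Steps most likely to fail

1. Step 14 (photooxygenation). Singlet oxygen may react in the ene mode at the C7 methyl or the C9 hydrogens, may add with poor face selectivity, or the peroxide may fragment on handling. The fallback is a stepwise cis-1,4-dioxygenation that sets out from 25. Buffered mCPBA should epoxidise the more electron-rich trisubstituted C7=C8 bond from the α face to give the 7α,8α-epoxide F1. Pd(PPh3)4-catalysed 1,4-addition of acid 32 (ionisation at C7 with inversion, carboxylate attack at C5 with inversion, net cis) would give the 5α-aroyloxy-8α-hydroxy-6-ene F2. Dess–Martin oxidation of the C8 alcohol then returns to the route at 33.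

2. Step 13 (ring-closing metathesis). The catalyst may be held up as an unreactive vinylcarbene on the conjugated diene, or oligomerise the arm instead of closing onto the hindered C4 vinyl group. The fallback masks the diene and sets out from 24. Chemoselective epoxidation (mCPBA, NaHCO3) of the trisubstituted olefin of the arm gives the monocyclic vinyl epoxide F3 as both epoxide diastereomers, so that the metathesis partner is an isolated vinyl group. Ring-closing metathesis would then give the bicyclic 7,8-epoxide F4, and oxygen transfer to PPh3 catalysed by CH3ReO3 regenerates the C7=C8 bond, returning to the route at 25.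

3. Step 15 (peroxide opening). The base may abstract the C5 hydrogen in competition with the C8 hydrogen, which would give the regioisomeric C5 ketone with a C8 alcohol. The fallback separates the two events and sets out from 27. Reduction of the O–O bond with thiourea in MeOH gives the 5α,8α-diol F5, and selective oxidation of the less hindered allylic C8 alcohol (MnO2, CH2Cl2) returns to the route at 28.

Further compounds
F1 | step 14 | 1β-acetoxy-7α,8α-epoxy-3β-isopropyl-7β,10β-dimethyl-4αH-bicyclo[5.3.0]dec-5-en-3α-ol | CC(=O)O[C@H]1C[C@@](O)(C(C)C)[C@H]2C=C[C@]3(C)O[C@@H]3C[C@]12C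
F2 | step 14 | 1β-acetoxy-5α-[4-(tert-butyldimethylsilyloxy)benzoyloxy]-3β-isopropyl-7,10β-dimethyl-4αH-bicyclo[5.3.0]dec-6-ene-3α,8α-diol | CC(=O)O[C@H]1C[C@@](O)(C(C)C)[C@H]2[C@H](OC(=O)c3ccc(O[Si](C)(C)C(C)(C)C)cc3)C=C(C)[C@H](O)C[C@]12C
F3 | step 13 | 1β-acetoxy-10α-[(3-methyl-3-vinyloxiran-2-yl)methyl]-3β-isopropyl-10β-methyl-4β-vinylcyclopentan-3α-ol (both epoxide diastereomers) | CC(=O)O[C@H]1C[C@@](O)(C(C)C)[C@@H](C=C)[C@]1(C)CC2OC2(C)C=C
F4 | step 13 | 1β-acetoxy-7,8-epoxy-3β-isopropyl-7,10β-dimethyl-4αH-bicyclo[5.3.0]dec-5-en-3α-ol (both epoxide diastereomers) | CC(=O)O[C@H]1C[C@@](O)(C(C)C)[C@H]2C=CC3(C)OC3C[C@]12C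
F5 | step 15 | 1β-acetoxy-3β-isopropyl-7,10β-dimethyl-4αH-bicyclo[5.3.0]dec-6-ene-3α,5α,8α-triol | CC(=O)O[C@H]1C[C@@](O)(C(C)C)[C@H]2[C@H](O)C=C(C)[C@H](O)C[C@]12C
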